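The earlier runs and the new flask come from a simulation for an exercise, and the scatter is random.

J is an intermediate, and you need the time one J lasts before it becomes L, set against the time asked about.

| flask | Q | D | remark | time |
|---|---|---|---|---|
| dawn | 0.42 M | 5 mol% | run made earlier |  |
| spring | 0.66 M | 5 mol% | run made earlier |  |
| summer | 0.30 M | 7.5 mol% | run made earlier |  |
| flask | 0.30 M | 5 mol% |  | 10 min |

- dawn (time / min: J / %, L / %): 2.50: 7.6, 35.3; 5.00: 6.7, 54.2; 8.00: 5.3, 64.2; 10.0: 6.6, 68.7
- spring (time / min: J / %, L / %): 0.833: 11.6, 17.1; 2.00: 8.2, 31.0; 4.00: 7.4, 48.8; 10.0: 3.6, 68.6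
- summer (time / min: J / %, L / %): 2.50: 8.0, 36.4; 5.00: 8.0, 52.5; 8.00: 5.6, 63.4; 10.0: 4.2, 69.2

(readings scatter by 1 percentage point)

* share of J in J plus L at 2.0 s
* share of J in J plus L at 40 s
* share of J in J plus L at 10 min
* which of J and L there is more of at 10 min

The spring run gives a rate constant. Between 0.833 min and 2.00 min, L gains per minute over mean J:

k = 1.20 /min

But L also returns to J. The pooled reading of L over J at 10 min is 14.3, so put that back in, subtracting mean L over this ratio from mean J:

k = 1.45 /min

τ = 0.690 min

Call τ the lifetime of J against first-order passage to L; it is a reading from the spring run.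

At 40 s, steady making of J gives a share of 64.1%, and one burst gives 38.1%. In spring, J plus L reached 28.7% by 0.833 min but gained just 10 percentage points more by 2.00 min, so making falls early and I take the middle, 51.1%. The same middle at 2.0 s gives 96.5%. At 10 min, far longer than τ, I estimate the share from the read ratio as 6.52%, with L ahead.

The forecast, reading “a sequential path”, gave 95%, 44% against my 51.1%, 6.5%, and L ahead.

The flask gives 97.2%, 50.7%, 6.89%, and L ahead, with 4.88% of J and 65.9% of L.

    Q + D ⇌ J + D, rate k1*[Q]*[D] forward; the back reaction follows from the equilibrium constant (K = 0.190, k = 1.35 /M/s)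
    J ⇌ L (K = 17.0, k = 0.0275 /s)
    D ⇌ G (K = 1.80, k = 0.0291 /s)

The neighbour flask is this flask with 0.075 M of Q. Carried over unchanged, τ = 0.690 min keeps the ends 38.1% and 64.1% at 40 s. The neighbour gives 97.3% at 2.0 s and 55.0% at 40 s, higher than the flask's share and inside those ends. At 10 min its share is 8.47%, above the 6.52% from the ratio, with 47.9% of L and 48% of Q left.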